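**Retrosynthetic overview**

1. Ring numbering: C1 = ketone, C2=C3, C4–C6 = carbinols. The target is traced back to its C4/C5 acetonide with C2–C3 saturated; the C2=C3 bond is put in last by dehydrogenation, which can only go towards C2 because C6 bears no hydrogen.
2. Key disconnection: C1–C6 (aldehyde-to-ketone benzoin addition, 6-exo) together with C1–C2. C1 is brought in as carbon monoxide, so the carbocycle is assembled from an acyclic vinyl ketone (C2–C6 plus side chain), CO and H2 in one operation.
3. Enabling feature: the acyloin C1(=O)–C6(OH)(alkyl) inside the six-membered ring C1–C6, next to the trans-4,5-diol. O4 and O5 can be tied into a temporary trans-fused dioxolane (a ring not in the target) that fixes the chair of the closing ring and steers C6.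
4. The vinyl ketone comes from the Weinreb amide of L-tartrate acetonide carrying one vinyl group (C3=C2; diester desymmetrised by mono-reduction, oxidation, methylenation) and the (Z)-henicos-12-enyl Grignard reagent (Wittig reaction of 12-bromododecanal with the nonyl ylide).
5. Ring order: dioxolane from the chiral pool first, carbocycle C1–C6 in the key step, dioxolane removed last.

Key step: step 8

Remark on the chemistry: the target is read as (4S,5R,6R)-4,5,6-trihydroxy-6-[(12Z)-henicos-12-en-1-yl]cyclohex-2-en-1-one (4-OH trans to 5-OH, 5-OH cis to 6-OH), and the three starting materials are taken to be commercial.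

**Route**

Step 1
Reactants: 1 12-bromododecan-1-ol
Product: 2 12-bromododecanal
Conditions: TEMPO (10 mol %), PhI(OAc)2, CH2Cl2, rt
Reagents that add atoms: none
Why: TEMPO-catalysed (oxoammonium) alcohol oxidation stops at the aldehyde under non-basic conditions that leave the primary bromide untouched.

Step 2
Reactants: 2 12-bromododecanal; 3 nonyltriphenylphosphonium bromide
Product: 5 (Z)-21-bromohenicos-9-ene, via nonylidenetriphenylphosphorane 4 (not isolated)
Conditions: 3, NaN(SiMe3)2, THF, 0 °C; then 2, −78 °C → rt
Reagents that add atoms: none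
Why: The Wittig reaction of a non-stabilised ylide under lithium-free conditions is kinetically controlled and should give the (Z)-alkene, while at −78 °C the ylide reacts with the aldehyde far faster than with the primary bromide.

Step 3
Reactants: 6 dimethyl (4R,5R)-2,2-dimethyl-1,3-dioxolane-4,5-dicarboxylate
Product: 7 methyl (4R,5S)-5-(hydroxymethyl)-2,2-dimethyl-1,3-dioxolane-4-carboxylate
Conditions: NaBH4 (0.55 equiv), MeOH, 0 °C
Reagents that add atoms: none
Why: Chemoselective NaBH4 reduction of an activated α-alkoxy ester; the diester is C2-symmetric, so reduction of either ester gives the same hydroxy ester, the limited hydride favours mono-reduction, and no stereocentre is touched.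

Step 4
Reactants: 7 methyl (4R,5S)-5-(hydroxymethyl)-2,2-dimethyl-1,3-dioxolane-4-carboxylate
Product: 8 methyl (4R,5R)-5-formyl-2,2-dimethyl-1,3-dioxolane-4-carboxylate
Conditions: TEMPO (10 mol %), PhI(OAc)2, CH2Cl2, rt
Reagents that add atoms: none
Why: TEMPO-catalysed oxidation gives the α-alkoxy aldehyde under neutral conditions that avoid epimerisation, and the trans-dioxolane is in any case the more stable arrangement.

Step 5
Reactants: 8 methyl (4R,5R)-5-formyl-2,2-dimethyl-1,3-dioxolane-4-carboxylate
Product: 9 methyl (4R,5S)-5-ethenyl-2,2-dimethyl-1,3-dioxolane-4-carboxylate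
Conditions: Ph3PCH3Br, KN(SiMe3)2, THF, 0 °C; then 8, −78 → 0 °C
Reagents that add atoms: methyltriphenylphosphonium bromide, C[P+](c1ccccc1)(c1ccccc1)c1ccccc1.[Br-]
Why: Wittig methylenation is selective for the aldehyde over the ester at low temperature and creates the C3=C2 vinyl group without touching the two dioxolane stereocentres.

Step 6
Reactants: 9 methyl (4R,5S)-5-ethenyl-2,2-dimethyl-1,3-dioxolane-4-carboxylate
Product: 10 (4R,5S)-5-ethenyl-N-methoxy-N,2,2-trimethyl-1,3-dioxolane-4-carboxamide
Conditions: MeNH(OMe)·HCl, i-PrMgCl, THF, −20 °C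
Reagents that add atoms: N,O-dimethylhydroxylamine hydrochloride, CNOC.Cl
Why: Direct aminolysis of the ester by the chloromagnesium amide of N,O-dimethylhydroxylamine (Weinreb amide formation) is well suited to activated α-alkoxy esters at −20 °C and should not epimerise the α-carbon.

Step 7
Reactants: 10 (4R,5S)-5-ethenyl-N-methoxy-N,2,2-trimethyl-1,3-dioxolane-4-carboxamide; 5 (Z)-21-bromohenicos-9-ene
Product: 12 (13Z)-1-[(4R,5S)-5-ethenyl-2,2-dimethyl-1,3-dioxolan-4-yl]docos-13-en-1-one, via (Z)-henicos-12-enylmagnesium bromide 11 (not isolated)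
Conditions: 5, Mg, THF, 40 °C; then 10, THF, 0 °C; aq NH4Cl
Reagents that add atoms: none
Why: Weinreb ketone synthesis: the Grignard reagent adds once because the magnesium-chelated tetrahedral intermediate collapses only on work-up, and the remote (Z)-alkene and the vinyl group are inert.

Step 8
Reactants: 12 (13Z)-1-[(4R,5S)-5-ethenyl-2,2-dimethyl-1,3-dioxolan-4-yl]docos-13-en-1-one
Product: 14 (3aR,4R,7aS)-4-hydroxy-4-[(12Z)-henicos-12-en-1-yl]-2,2-dimethylhexahydro-1,3-benzodioxol-5-one, via linear keto aldehyde 13 (not isolated)
Conditions: Rh(acac)(CO)2 (1 mol %), Xantphos (3 mol %), CO/H2 (1:1, 20 bar), 3-benzyl-5-(2-hydroxyethyl)-4-methylthiazolium chloride (20 mol %), Et3N (50 mol %), toluene/t-AmOH, 0.02 M, 70 °C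
Reagents that add atoms: carbon monoxide, [C-]#[O+]
Why: Proposed new method: two catalytic cycles run side by side; Rh/Xantphos linear hydroformylation turns the vinyl group into the aldehyde of 13 (C1 from CO, bond C1–C2), the thiazol-2-ylidene released from the thiazolium salt by Et3N adds to that aldehyde, the resulting Breslow intermediate attacks the C6 ketone through C1 and loss of the carbene leaves the α-ketol, the closest known reaction types being the tandem hydroformylation/acyloin reaction of terminal alkenes (intermolecular, aldehyde to aldehyde) and the azolium-catalysed intramolecular crossed aldehyde–ketone benzoin cyclisation of isolated 6-oxo aldehydes. The carbocycle closes in the 6-exo-trig mode, C1 adding to the C6=O that lies outside the forming ring. C6 is the only new stereocentre and is controlled by the temporary trans-fused dioxolane: O4 and O5 are held diequatorial on the chair-like transition state, the C5–O bond is anti to the forming C1–C6 bond (polar Felkin–Anh arrangement) and the long alkyl chain takes the equatorial position anti to C5–C4, so that the new C6–OH is axial and cis to O5 as in the target, the small sulfur flank of the thiazole tolerating the gauche contact with the chain. The step needs linear over branched and terminal over internal alkene selectivity, which the wide-bite-angle diphosphine and the CO pressure should secure, and it needs the aldehyde, not the ketone, to become the acyl-anion donor, which is inherent because only aldehydes form Breslow intermediates. Cyclisation should outrun intermolecular acyloin and aldol reactions because the aldehyde is released slowly and stays at low concentration, and C5 is not at risk because the trans-dioxolane is the more stable epimer.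

Step 9
Reactants: 14 (3aR,4R,7aS)-4-hydroxy-4-[(12Z)-henicos-12-en-1-yl]-2,2-dimethylhexahydro-1,3-benzodioxol-5-one
Product: 16 (3aR,4R,7aS)-4-[(12Z)-henicos-12-en-1-yl]-2,2-dimethyl-4-(trimethylsilyloxy)-3a,7a-dihydro-1,3-benzodioxol-5(4H)-one, via bis(trimethylsilyl) enol ether 15 (not isolated)
Conditions: LiN(SiMe3)2, Me3SiCl, THF, −78 → 0 °C; then Pd(OAc)2, MeCN, rt
Reagents that add atoms: chlorotrimethylsilane, C[Si](C)(C)Cl
Why: Saegusa–Ito oxidation: because C6 is quaternary the ketone can enolise only towards C2, so silylation gives one silyl enol ether (the tertiary hydroxyl is silylated as well) and Pd(OAc)2 then forms the C2=C3 bond by β-hydride elimination without touching C4–C6.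

Step 10
Reactants: 16 (3aR,4R,7aS)-4-[(12Z)-henicos-12-en-1-yl]-2,2-dimethyl-4-(trimethylsilyloxy)-3a,7a-dihydro-1,3-benzodioxol-5(4H)-one
Product: 17 (4S,5R,6R)-4,5,6-trihydroxy-6-[(12Z)-henicos-12-en-1-yl]cyclohex-2-en-1-one
Conditions: AcOH/H2O (4:1), 40 °C
Reagents that add atoms: none
Why: Acid-catalysed hydrolysis (acetal and silyl ether cleavage) should remove the strained trans-fused acetonide and the tertiary trimethylsilyl ether under mild conditions that leave the three carbinol centres, the enone and the (Z)-alkene untouched.

**Compound list**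

1 | 12-bromododecan-1-ol | OCCCCCCCCCCCCBr | starting material
2 | 12-bromododecanal | O=CCCCCCCCCCCCBr | intermediate
3 | nonyltriphenylphosphonium bromide | CCCCCCCCC[P+](c1ccccc1)(c1ccccc1)c1ccccc1.[Br-] | starting material
4 | nonylidenetriphenylphosphorane (not isolated) | CCCCCCCCC=P(c1ccccc1)(c1ccccc1)c1ccccc1 | intermediate
5 | (Z)-21-bromohenicos-9-ene [(Z)-1-bromohenicos-12-ene] | CCCCCCCC/C=C\CCCCCCCCCCCBr | intermediate
6 | dimethyl (4R,5R)-2,2-dimethyl-1,3-dioxolane-4,5-dicarboxylate (dimethyl 2,3-O-isopropylidene-L-tartrate) | COC(=O)[C@@H]1OC(C)(C)O[C@H]1C(=O)OC | starting material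
7 | methyl (4R,5S)-5-(hydroxymethyl)-2,2-dimethyl-1,3-dioxolane-4-carboxylate | COC(=O)[C@@H]1OC(C)(C)O[C@H]1CO | intermediate
8 | methyl (4R,5R)-5-formyl-2,2-dimethyl-1,3-dioxolane-4-carboxylate | COC(=O)[C@@H]1OC(C)(C)O[C@H]1C=O | intermediate
9 | methyl (4R,5S)-5-ethenyl-2,2-dimethyl-1,3-dioxolane-4-carboxylate | COC(=O)[C@@H]1OC(C)(C)O[C@H]1C=C | intermediate
10 | (4R,5S)-5-ethenyl-N-methoxy-N,2,2-trimethyl-1,3-dioxolane-4-carboxamide | CON(C)C(=O)[C@@H]1OC(C)(C)O[C@H]1C=C | intermediate
11 | (Z)-henicos-12-enylmagnesium bromide (not isolated) | CCCCCCCC/C=C\CCCCCCCCCCC[Mg]Br | intermediate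
12 | (13Z)-1-[(4R,5S)-5-ethenyl-2,2-dimethyl-1,3-dioxolan-4-yl]docos-13-en-1-one | CCCCCCCC/C=C\CCCCCCCCCCCC(=O)[C@@H]1OC(C)(C)O[C@H]1C=C | intermediate
13 | 3-[(4S,5R)-5-[(13Z)-docos-13-enoyl]-2,2-dimethyl-1,3-dioxolan-4-yl]propanal (not isolated) | CCCCCCCC/C=C\CCCCCCCCCCCC(=O)[C@@H]1OC(C)(C)O[C@H]1CCC=O | intermediate
14 | (3aR,4R,7aS)-4-hydroxy-4-[(12Z)-henicos-12-en-1-yl]-2,2-dimethylhexahydro-1,3-benzodioxol-5-one (trans-fused; benzodioxole C4 = target C6, C5 = target C1) | CCCCCCCC/C=C\CCCCCCCCCCC[C@]1(O)C(=O)CC[C@@H]2OC(C)(C)O[C@@H]12 | intermediate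
15 | (3aR,4R,7aS)-4-[(12Z)-henicos-12-en-1-yl]-2,2-dimethyl-4,5-bis(trimethylsilyloxy)-3a,4,7,7a-tetrahydro-1,3-benzodioxole (not isolated) | CCCCCCCC/C=C\CCCCCCCCCCC[C@]1(O[Si](C)(C)C)C(O[Si](C)(C)C)=CC[C@@H]2OC(C)(C)O[C@@H]12 | intermediate
16 | (3aR,4R,7aS)-4-[(12Z)-henicos-12-en-1-yl]-2,2-dimethyl-4-(trimethylsilyloxy)-3a,7a-dihydro-1,3-benzodioxol-5(4H)-one | CCCCCCCC/C=C\CCCCCCCCCCC[C@]1(O[Si](C)(C)C)C(=O)C=C[C@@H]2OC(C)(C)O[C@@H]12 | intermediate
17 | (4S,5R,6R)-4,5,6-trihydroxy-6-[(12Z)-henicos-12-en-1-yl]cyclohex-2-en-1-one | CCCCCCCC/C=C\CCCCCCCCCCC[C@]1(O)C(=O)C=C[C@H](O)[C@H]1O | target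

**Step count and risks**

Total step count: 10. Longest linear sequence: 8 steps (steps 3 to 10, from 6 to 17).

Steps most likely to fail:

1. Step 8 (Proposed new method). The two catalysts may inhibit each other through binding of the carbene to rhodium. The facial selectivity at C6 may also be poor, because the hydrogen-bonded benzoin transition state could place the chain axial instead of equatorial. The fallback uses known chemistry, sets out from 12 and comes back at 14. It gives up the tandem and runs two separate steps: hydroformylation alone (Rh(acac)(CO)2, Xantphos, CO/H2, toluene, 60 °C) with isolation of the keto aldehyde 13, then the established intramolecular crossed aldehyde–ketone benzoin cyclisation of the isolated 6-oxo aldehyde. That cyclisation would be run under catalyst control with an enantiopure aminoindanol-derived triazolium salt and DBU in THF, the antipode of the catalyst being chosen so that it reinforces the substrate bias. It makes no compound outside the list, F0.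

2. Step 9. The palladium hydride formed in the β-hydride elimination may isomerise or migrate the remote (Z)-alkene, and premature loss of the enol silyl group would return the saturated ketone. The fallback sets out from 14, passes through the same silyl enol ether 15 and comes back at 16 without any palladium. Selenenylation of 15 with PhSeCl in THF at −78 °C, where the silyl enol ether reacts far faster than the isolated alkene, should give the α-selanyl ketone (3aR,4R,7aS)-4-[(12Z)-henicos-12-en-1-yl]-2,2-dimethyl-6-(phenylselanyl)-4-(trimethylsilyloxy)hexahydro-1,3-benzodioxol-5-one F1 as a mixture of epimers at the selenium-bearing carbon. Oxidation with NaIO4 and NaHCO3 in aqueous THF and selenoxide syn-elimination at room temperature, which can only go towards C3, should then give 16.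

3. Step 3. Over-reduction to the diol and incomplete conversion may leave a statistical mixture, since both esters are equivalent. The fallback sets out from 6 and comes back at 7. Mono-saponification with one equivalent of KOH in MeOH should give the half-ester (4R,5R)-5-(methoxycarbonyl)-2,2-dimethyl-1,3-dioxolane-4-carboxylic acid F2. Chemoselective reduction of the carboxylic acid in the presence of the ester with BH3·SMe2 in THF at 0 °C should then give 7.

**Further compounds**

F0 | step 8 | none | none
F1 | step 9 | (3aR,4R,7aS)-4-[(12Z)-henicos-12-en-1-yl]-2,2-dimethyl-6-(phenylselanyl)-4-(trimethylsilyloxy)hexahydro-1,3-benzodioxol-5-one (both epimers at the selenium-bearing carbon) | CCCCCCCC/C=C\CCCCCCCCCCC[C@]1(O[Si](C)(C)C)C(=O)C([Se]c3ccccc3)C[C@@H]2OC(C)(C)O[C@@H]12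
F2 | step 3 | (4R,5R)-5-(methoxycarbonyl)-2,2-dimethyl-1,3-dioxolane-4-carboxylic acid | COC(=O)[C@@H]1OC(C)(C)O[C@H]1C(=O)O
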